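**Retrosynthetic overview**

1. The target, (R)-5,7-dihydroxy-6-(1-methylpiperidin-2-yl)flavone, comes from its 5,7-di-O-methyl ether. The pyranone ring C is made from an o-hydroxyacetophenone and benzoyl chloride; its ring oxygen O1 is the one phenol oxygen para to the piperidine-bearing carbon, kept distinct from the two methoxy oxygens from the start, which fixes 6- and not 8-substitution.
2. The acetophenone comes from a 4-(piperidin-2-yl)-3,5-dimethoxyphenol by Fries acylation; the N-methyl group comes from reductive amination and the C2 stereocentre (R) from asymmetric hydrogenation of a cyclic 2-aryl ketimine.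
3. Key disconnection: the ketimine comes from cyclopentanone oxime mesylate and an aryl Grignard reagent. A Beckmann ring expansion inserts N into the cyclopentane ring to give the six-membered azacycle, and the imidoyl carbon is arylated in the same flask, which forms the flavone-C6 to piperidine-C2 bond.
4. Enabling feature: piperidine C3–C6 are four unsubstituted CH2 groups, so C2–C6 map onto a symmetrical cyclopentanone oxime (either α-carbon migrates to the same product, and C2 emerges as the electrophilic carbon). Flavone C6 lies between the oxygen-bearing C5 and C7, i.e. between the two methoxy groups of a resorcinol diether, which is the site of directed ortho-lithiation.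
5. Ring order: A ring (commercial 3,5-dimethoxyphenol), then piperidine ring (step 3, from a cyclopentane), then pyranone ring C (step 8); the B ring comes from benzoyl chloride.

Key step: step 3

Assumption (chemistry): the benzylic C2–N stereocentre of the electron-rich 2-arylpiperidine is taken to be stable below about 45 °C but at risk in hot protic acid (reversible C–N ionisation), so every step after step 4 is kept at or below that temperature.

**Route**

Step 1
Reactants: 1 3,5-dimethoxyphenol
Product: 2 (3,5-dimethoxyphenoxy)tri(propan-2-yl)silane
Conditions: TIPSCl, imidazole, DMF, rt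
Reagents that add atoms: triisopropylsilyl chloride, CC(C)[Si](Cl)(C(C)C)C(C)C
Why: Routine O-silylation of a phenol; the bulky, non-coordinating TIPS ether should survive n-BuLi and leave the carbon between the two methoxy groups as the only doubly activated lithiation site.

Step 2
Reactants: 3 cyclopentanone oxime
Product: 4 cyclopentanone O-(methylsulfonyl)oxime
Conditions: MsCl, Et3N, CH2Cl2, −20 °C; cold aqueous work-up, used at once
Reagents that add atoms: methanesulfonyl chloride, CS(=O)(=O)Cl
Why: O-sulfonylation of a ketoxime turns the N–OH into a leaving group for the Beckmann rearrangement; low temperature and immediate use guard against premature rearrangement of the labile sulfonate.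

Step 3
Reactants: 2 (3,5-dimethoxyphenoxy)tri(propan-2-yl)silane; 4 cyclopentanone O-(methylsulfonyl)oxime
Product: 8 6-[2,6-dimethoxy-4-(triisopropylsilyloxy)phenyl]-2,3,4,5-tetrahydropyridine, via aryllithium 5 (not isolated), via arylmagnesium bromide 6 (not isolated), via lactim mesylate 7 (not isolated)
Conditions: n-BuLi, Et2O, 0 °C → rt; MgBr2·OEt2, 0 °C; then 4, toluene, −78 → 0 °C
Reagents that add atoms: none
Why: Directed ortho-lithiation of 2 should occur at the carbon between the two methoxy groups (cooperative coordination; the TIPS ether neither directs nor migrates), and Li→Mg exchange gives the Lewis-acidic aryl Grignard 6. Coordination of Mg(II) to the sulfonate of 4 should trigger N–O ionisation with concerted anti 1,2-shift of a ring CH2 from carbon to nitrogen, enlarging the cyclopentane ring by insertion of N to the six-membered lactim mesylate 7 (collapsed nitrilium–sulfonate ion pair), whose imidoyl carbon is then arylated by 6 with loss of magnesium sulfonate to give ketimine 8. The closest known reaction type is the organoaluminium- or Grignard-promoted Beckmann rearrangement–alkylation of cycloalkanone oxime sulfonates, which turns cyclopentanone oxime sulfonates into 2-substituted 3,4,5,6-tetrahydropyridines. No ring is closed by cyclisation: the piperidine ring arises by ring expansion (1,2-C→N shift), and no stereocentre is created, since C2 emerges as an sp2 carbon that is set in step 4. The step needs regioselective metalation (secured by the two flanking methoxy groups), freedom from migration regiochemistry (secured by the symmetry of the oxime), and mono-arylation at carbon rather than attack at sulfur or α-deprotonation (favoured by low temperature, the non-polar medium and the inertness of the hindered di-ortho-substituted ketimine 8 to a second addition).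

Step 4
Reactants: 8 6-[2,6-dimethoxy-4-(triisopropylsilyloxy)phenyl]-2,3,4,5-tetrahydropyridine
Product: 9 (2R)-2-[2,6-dimethoxy-4-(triisopropylsilyloxy)phenyl]piperidine
Conditions: H2 (50 bar), [Ir(cod)Cl]2 (1 mol %), f-Binaphane (2.2 mol %, antipode delivering H to the Si face), I2 (10 mol %), CH2Cl2, rt
Reagents that add atoms: none
Why: Iridium–bisphosphine/iodine asymmetric hydrogenation of cyclic 2-aryl ketimines is an established reaction type; the C2 stereocentre is set by catalyst-controlled hydride delivery to the Si face of C=N (priorities N > aryl C > CH2), giving the R amine, with silyl and methyl ethers inert.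

Step 5
Reactants: 9 (2R)-2-[2,6-dimethoxy-4-(triisopropylsilyloxy)phenyl]piperidine
Product: 10 (2R)-2-[2,6-dimethoxy-4-(triisopropylsilyloxy)phenyl]-1-methylpiperidine
Conditions: 37% aq. HCHO, NaBH(OAc)3, 1,2-dichloroethane, rt
Reagents that add atoms: formaldehyde, C=O
Why: Reductive amination through the exocyclic N-methyleneiminium ion should methylate the secondary amine without touching C2, and both ortho positions of the aryl ring are blocked, so no Pictet–Spengler-type closure can compete.

Step 6
Reactants: 10 (2R)-2-[2,6-dimethoxy-4-(triisopropylsilyloxy)phenyl]-1-methylpiperidine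
Product: 11 3,5-dimethoxy-4-[(2R)-1-methylpiperidin-2-yl]phenol
Conditions: TBAF, AcOH (1:1), THF, 0 °C → rt
Reagents that add atoms: none
Why: Buffered fluoride desilylation of an aryl silyl ether is mild and should free only the phenol para to the piperidine-bearing carbon, the oxygen destined to become O1 of the chromone.

Step 7
Reactants: 11 3,5-dimethoxy-4-[(2R)-1-methylpiperidin-2-yl]phenol
Product: 13 1-[6-hydroxy-2,4-dimethoxy-3-[(2R)-1-methylpiperidin-2-yl]phenyl]ethan-1-one, via aryl acetate 12 (not isolated)
Conditions: Ac2O (1.5 equiv), BF3·OEt2 (4 equiv), CH2Cl2, 0 → 40 °C; then aq. NaHCO3/MeOH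
Reagents that add atoms: acetic anhydride, CC(=O)OC(C)=O
Why: O-acetylation followed by BF3-mediated Fries rearrangement should place the acetyl group ortho to the phenol oxygen (the two free ring positions are equivalent), while chelation of boron by the free ortho-hydroxy ketone should spare the neighbouring methoxy group and the amine is simply held as its BF3 adduct.

Step 8
Reactants: 13 1-[6-hydroxy-2,4-dimethoxy-3-[(2R)-1-methylpiperidin-2-yl]phenyl]ethan-1-one
Product: 15 5,7-dimethoxy-6-[(2R)-1-methylpiperidin-2-yl]-2-phenyl-4H-chromen-4-one, via β-diketone 14 (not isolated)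
Conditions: LiHMDS (3.3 equiv), THF, −78 °C; BzCl (1.05 equiv), −78 °C → rt; then AcOH, conc. HCl, rt → 40 °C
Reagents that add atoms: benzoyl chloride, O=C(Cl)c1ccccc1
Why: Baker–Venkataraman-type aroylation of the phenoxide–enolate dianion should give the 1,3-diketone, and acid cyclodehydration through the only free phenol closes the pyranone ring (6-exo-trig hemiketal formation, then loss of water), so that O1 is the oxygen para to the piperidine-bearing carbon and the 6-substituted flavone results.

Step 9
Reactants: 15 5,7-dimethoxy-6-[(2R)-1-methylpiperidin-2-yl]-2-phenyl-4H-chromen-4-one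
Product: 16 5,7-dihydroxy-6-[(2R)-1-methylpiperidin-2-yl]-2-phenyl-4H-chromen-4-one
Conditions: BBr3 (6 equiv), CH2Cl2, −78 °C → rt; MeOH quench, aq. NaHCO3
Reagents that add atoms: none
Why: Lewis acid O-demethylation with BBr3 should cleave both aryl methyl ethers (the 5-OMe assisted by chelation to C4=O) at or below room temperature, where the boron-bound phenoxides and the complexed amine should not ionise the benzylic C–N bond.

**Compound list**

1 | 3,5-dimethoxyphenol | COc1cc(O)cc(OC)c1 | starting material
2 | (3,5-dimethoxyphenoxy)tri(propan-2-yl)silane | COc1cc(O[Si](C(C)C)(C(C)C)C(C)C)cc(OC)c1 | intermediate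
3 | cyclopentanone oxime | ON=C1CCCC1 | starting material
4 | cyclopentanone O-(methylsulfonyl)oxime | CS(=O)(=O)ON=C1CCCC1 | intermediate
5 | [2,6-dimethoxy-4-(triisopropylsilyloxy)phenyl]lithium | [Li]c1c(OC)cc(O[Si](C(C)C)(C(C)C)C(C)C)cc1OC | intermediate (not isolated)
6 | [2,6-dimethoxy-4-(triisopropylsilyloxy)phenyl]magnesium bromide | Br[Mg]c1c(OC)cc(O[Si](C(C)C)(C(C)C)C(C)C)cc1OC | intermediate (not isolated)
7 | 3,4,5,6-tetrahydropyridin-2-yl methanesulfonate | CS(=O)(=O)OC1=NCCCC1 | intermediate (not isolated)
8 | 6-[2,6-dimethoxy-4-(triisopropylsilyloxy)phenyl]-2,3,4,5-tetrahydropyridine | COc1cc(O[Si](C(C)C)(C(C)C)C(C)C)cc(OC)c1C1=NCCCC1 | intermediate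
9 | (2R)-2-[2,6-dimethoxy-4-(triisopropylsilyloxy)phenyl]piperidine | N1CCCC[C@@H]1c1c(OC)cc(O[Si](C(C)C)(C(C)C)C(C)C)cc1OC | intermediate
10 | (2R)-2-[2,6-dimethoxy-4-(triisopropylsilyloxy)phenyl]-1-methylpiperidine | CN1CCCC[C@@H]1c1c(OC)cc(O[Si](C(C)C)(C(C)C)C(C)C)cc1OC | intermediate
11 | 3,5-dimethoxy-4-[(2R)-1-methylpiperidin-2-yl]phenol | CN1CCCC[C@@H]1c1c(OC)cc(O)cc1OC | intermediate
12 | 3,5-dimethoxy-4-[(2R)-1-methylpiperidin-2-yl]phenyl acetate | CN1CCCC[C@@H]1c1c(OC)cc(OC(C)=O)cc1OC | intermediate (not isolated)
13 | 1-[6-hydroxy-2,4-dimethoxy-3-[(2R)-1-methylpiperidin-2-yl]phenyl]ethan-1-one | CN1CCCC[C@@H]1c1c(OC)cc(O)c(C(C)=O)c1OC | intermediate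
14 | 1-[6-hydroxy-2,4-dimethoxy-3-[(2R)-1-methylpiperidin-2-yl]phenyl]-3-phenylpropane-1,3-dione | CN1CCCC[C@@H]1c1c(OC)cc(O)c(C(=O)CC(=O)c2ccccc2)c1OC | intermediate (not isolated)
15 | 5,7-dimethoxy-6-[(2R)-1-methylpiperidin-2-yl]-2-phenyl-4H-chromen-4-one | CN1CCCC[C@@H]1c1c(OC)cc2oc(-c3ccccc3)cc(=O)c2c1OC | intermediate
16 | 5,7-dihydroxy-6-[(2R)-1-methylpiperidin-2-yl]-2-phenyl-4H-chromen-4-one | CN1CCCC[C@@H]1c1c(O)cc2oc(-c3ccccc3)cc(=O)c2c1O | target

**Step count and risks**

Total step count: 9. Longest linear sequence: 8 steps (steps 1, 3, 4, 5, 6, 7, 8, 9 from 3,5-dimethoxyphenol); step 2 is the one-step branch.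

Steps most likely to fail:

1. Step 3. Aryl transfer from the hindered di-ortho-methoxyaryl Grignard may be outpaced by attack at sulfur or by α-deprotonation and decomposition of the sulfonate, so that rearrangement and arylation do not mesh in one flask. Fallback: the two events are separated while the ring expansion is kept. Setting out from oxime 3, a classical acid-mediated Beckmann rearrangement should give piperidin-2-one F1. O-methylation with trimethyloxonium tetrafluoroborate (CH2Cl2, rt, then aq. K2CO3) should give the lactim ether 6-methoxy-2,3,4,5-tetrahydropyridine F2. Addition–elimination of aryllithium 5 (made from 2 as in step 3; Et2O/THF, −78 °C → rt) at the lactim carbon should then deliver ketimine 8, where the route is rejoined.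

2. Step 4. The di-ortho-methoxyaryl group is twisted out of the C=N plane, which may give poor facial discrimination and slow turnover at the hindered ketimine. Fallback: setting out from 8, non-selective reduction with NaBH4 (MeOH, 0 °C) should give racemic 2-[2,6-dimethoxy-4-(triisopropylsilyloxy)phenyl]piperidine F3. Its enantiomers are separated by preparative chromatography on a chiral stationary phase; the R enantiomer is 9, where the route is rejoined.

3. Step 7. Lewis-acid cleavage of the methoxy group flanked by the new ketone and the piperidine may compete. This would erase the oxygen differentiation on which the 6- versus 8-regiochemistry rests; sluggish acyl transfer in the presence of the amine–BF3 adduct is the second concern. Fallback: setting out from 11, magnesium-mediated ortho-formylation (MgCl2, Et3N, paraformaldehyde, MeCN, 60 °C) should give 6-hydroxy-2,4-dimethoxy-3-[(2R)-1-methylpiperidin-2-yl]benzaldehyde F4. Addition of lithium phenylacetylide (2.2 equiv, THF, −78 °C) should give the propargylic alcohol 1-[6-hydroxy-2,4-dimethoxy-3-[(2R)-1-methylpiperidin-2-yl]phenyl]-3-phenylprop-2-yn-1-ol F5 (carbinol epimers). MnO2 oxidation (CH2Cl2, rt) should give the ynone 1-[6-hydroxy-2,4-dimethoxy-3-[(2R)-1-methylpiperidin-2-yl]phenyl]-3-phenylprop-2-yn-1-one F6. Base-mediated 6-endo-dig oxa-Michael closure (K2CO3, acetone, rt) should then give flavone 15, where the route is rejoined without any Lewis acid and without step 8.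

**Further compounds**

F1 | step 3 | piperidin-2-one | O=C1CCCCN1
F2 | step 3 | 6-methoxy-2,3,4,5-tetrahydropyridine | COC1=NCCCC1
F3 | step 4 | racemic 2-[2,6-dimethoxy-4-(triisopropylsilyloxy)phenyl]piperidine | COc1cc(O[Si](C(C)C)(C(C)C)C(C)C)cc(OC)c1C1CCCCN1
F4 | step 7 | 6-hydroxy-2,4-dimethoxy-3-[(2R)-1-methylpiperidin-2-yl]benzaldehyde | CN1CCCC[C@@H]1c1c(OC)cc(O)c(C=O)c1OC
F5 | step 7 | 1-[6-hydroxy-2,4-dimethoxy-3-[(2R)-1-methylpiperidin-2-yl]phenyl]-3-phenylprop-2-yn-1-ol | CN1CCCC[C@@H]1c1c(OC)cc(O)c(C(O)C#Cc2ccccc2)c1OC
F6 | step 7 | 1-[6-hydroxy-2,4-dimethoxy-3-[(2R)-1-methylpiperidin-2-yl]phenyl]-3-phenylprop-2-yn-1-one | CN1CCCC[C@@H]1c1c(OC)cc(O)c(C(=O)C#Cc2ccccc2)c1OC
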